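**Retrosynthetic overview**

1. The target comes from a bicyclic diol mono-angelate by aroylation of the C6 hydroxyl and release of the phenol; the seven-membered ring is opened at C8=C9 (ring-closing metathesis of a vinyl group and a methallyl group).
2. The methallyl carbinol (C6–C7 bond) comes from a chelation-controlled Barbier addition to a cyclopentane β-hydroxy aldehyde.
3. The five-membered ring (C4–C5 bond, stereocenters C4 and C5) comes from an intramolecular Mukaiyama-type aldol addition of a Z-enol carbamate to an isopropyl ketone, itself made from the distal geranyl olefin by epoxidation and Meinwald rearrangement.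
4. The key C1–C10 bond (quaternary C1, carbinol C10) comes from a Hoppe homoaldol reaction: the (−)-sparteine-lithiated, titanated geranyl carbamate, a chiral homoenolate (d3) equivalent, adds through its γ-carbon to acrolein.
5. Ring order: cyclopentane first, cycloheptene second; building blocks are geraniol, acrolein, angelic acid, methallyl bromide and 4-acetoxybenzoyl chloride.

Core numbering used below: C1 = methyl-bearing ring-fusion carbon, C2/C3 = ring CH2, C4 = C(OH)(isopropyl), C5 = ring-fusion CH, C6 = aroyloxy carbon, C7 = CH2, C8=C9 = ring olefin, C10 = angeloyloxy carbon.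

Assumption: the (−)-sparteine complex of lithiated 3 has the S configuration at the lithium-bearing carbon and is titanated with inversion, as for (E)-but-2-enyl carbamates.

**Route**

Step 1
Reactants: 1 geraniol [(2E)-3,7-dimethylocta-2,6-dien-1-ol]; 2 N,N-diisopropylcarbamoyl chloride
Product: 3 (2E)-3,7-dimethylocta-2,6-dien-1-yl N,N-diisopropylcarbamate
Conditions: NaH, THF, 0 °C; then 2, reflux
Reagents that add atoms: N,N-diisopropylcarbamoyl chloride, CC(C)N(C(C)C)C(=O)Cl
Why: O-carbamoylation of the sodium alkoxide gives the hindered carbamate that later directs α-lithiation and resists nucleophiles; no stereocenter is formed and the E-olefin is untouched.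

Step 2
Reactants: 3 (2E)-3,7-dimethylocta-2,6-dien-1-yl N,N-diisopropylcarbamate; 4 acrolein
Product: 7 (1Z,3S,4R)-4-hydroxy-3-methyl-3-(4-methylpent-3-en-1-yl)hexa-1,5-dien-1-yl N,N-diisopropylcarbamate, via lithiated carbamate 5 (not isolated), via allyltitanium reagent 6 (not isolated)
Conditions: s-BuLi, (−)-sparteine, pentane/cyclohexane, −78 °C; Ti(OiPr)4, −78 °C; acrolein, −78 °C; then H2O
Reagents that add atoms: acrolein, C=CC=O
Why: Proposed new method: Hoppe homoaldol reaction extended to a γ,γ-disubstituted allyl carbamate – carbamate-directed α-lithiation in the sparteine complex gives (S)-5, Ti(OiPr)4 titanates with inversion to (R)-6, and acrolein is delivered to the γ-carbon through a Zimmerman–Traxler chair (vinyl equatorial, E-chain equatorial, Z-methyl axial, carbamoyloxy axial), so the quaternary carbon (3S), the carbinol (4R) and the Z-enol carbamate all follow from the E-olefin geometry and the C–Ti configuration; closest known reaction: the sparteine-mediated homoaldol reaction of (E)-but-2-enyl N,N-diisopropylcarbamate with aldehydes.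

Step 3
Reactants: 7 homoaldol adduct; 8 angelic acid [(2Z)-2-methylbut-2-enoic acid]
Product: 10 (1Z,3S,4R)-1-[(diisopropylcarbamoyl)oxy]-3-methyl-3-(4-methylpent-3-en-1-yl)hexa-1,5-dien-4-yl (2Z)-2-methylbut-2-enoate, via mixed anhydride 9 (not isolated)
Conditions: 8, 2,4,6-trichlorobenzoyl chloride, Et3N, toluene, rt; then 7, 80 °C
Reagents that add atoms: angelic acid, C/C=C(/C)C(=O)O
Why: Yamaguchi-type mixed-anhydride esterification run without a nucleophilic catalyst, so the Z-olefin of the angelate does not isomerise to the tiglate; acylation at oxygen leaves the carbinol configuration unchanged and masks the hydroxyl for steps 5 and 6.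

Step 4
Reactants: 10 angelate triene
Product: 11 (1Z,3S,4R)-1-[(diisopropylcarbamoyl)oxy]-3-[2-(3,3-dimethyloxiran-2-yl)ethyl]-3-methylhexa-1,5-dien-4-yl (2Z)-2-methylbut-2-enoate (both epimers at the oxirane CH)
Conditions: mCPBA (1.05 equiv), NaHCO3, CH2Cl2, 0 °C
Reagents that add atoms: mCPBA, O=C(OO)c1cccc(Cl)c1
Why: Prilezhaev epoxidation is fastest at the electron-rich trisubstituted dialkyl olefin (the vinyl group, the conjugated angelate and the hindered, carbamate-deactivated enol olefin are slower); the new oxirane stereocenter is uncontrolled but becomes a carbonyl carbon in step 5.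

Step 5
Reactants: 11 epoxide
Product: 12 (1Z,3S,4R)-1-[(diisopropylcarbamoyl)oxy]-3-methyl-3-(4-methyl-3-oxopentyl)hexa-1,5-dien-4-yl (2Z)-2-methylbut-2-enoate
Conditions: BF3·OEt2 (0.3 equiv), CH2Cl2, −78 to −30 °C
Reagents that add atoms: none
Why: Meinwald rearrangement – Lewis-acid opening at the tertiary oxirane carbon followed by a 1,2-hydride shift gives the isopropyl ketone from both epimers; six-membered cation–olefin closure is disfavoured because the enol carbon is neopentylic and only weakly nucleophilic.

Step 6
Reactants: 12 keto enol carbamate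
Product: 13 (1R)-1-[(1S,2R,3R)-2-formyl-3-hydroxy-1-methyl-3-(propan-2-yl)cyclopentyl]prop-2-en-1-yl (2Z)-2-methylbut-2-enoate
Conditions: TiCl4 (2.2 equiv), CH2Cl2, −78 °C; then H2O
Reagents that add atoms: none
Why: Proposed new method: intramolecular Mukaiyama-type aldol addition (5-enolexo-exo-trig) in which the Z-enol carbamate is the π-nucleophile toward the TiCl4-activated ketone and the carbamoyl group is lost to chloride to unveil the aldehyde; allylic 1,3-strain with the Z-carbamoyloxy group puts the C1 methyl, not the bulky acyloxyallyl arm, in the olefin plane so the formyl group ends cis to the methyl, and titanium bridging of ketone and carbamate oxygens together with the isopropyl group avoiding the formyl-bearing carbon puts the new hydroxyl cis to the formyl group, which is also the thermodynamically preferred arrangement (small groups Me, CHO, OH on one face); closest known reactions: TiCl4-mediated aldol additions of enol acetates and BF3-mediated additions of homoaldol enol carbamates to oxocarbenium ions.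

Step 7
Reactants: 13 hydroxy aldehyde; 14 3-bromo-2-methylprop-1-ene (methallyl bromide)
Product: 16 (1R)-1-[(1S,2S,3R)-3-hydroxy-2-[(1S)-1-hydroxy-3-methylbut-3-en-1-yl]-1-methyl-3-(propan-2-yl)cyclopentyl]prop-2-en-1-yl (2Z)-2-methylbut-2-enoate, via 2-methylallylzinc bromide 15 (not isolated)
Conditions: Zn dust, THF/sat. aq. NH4Cl, 0 °C to rt
Reagents that add atoms: 3-bromo-2-methylprop-1-ene, C=C(C)CBr
Why: Barbier allylation in aqueous medium tolerates the ester and the free tertiary alcohol; zinc chelated between the cis tertiary hydroxyl and the aldehyde oxygen fixes the carbonyl, and attack on its exposed outer face (Cram-chelate model, on the side of the C5 hydrogen) gives the (S)-carbinol at C6.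

Step 8
Reactants: 16 diene diol
Product: 17 (3R,3aS,4S,8R,8aS)-3,4-dihydroxy-6,8a-dimethyl-3-(propan-2-yl)-1,2,3,3a,4,5,8,8a-octahydroazulen-8-yl (2Z)-2-methylbut-2-enoate (ring numbering as in the target)
Conditions: second-generation Grubbs catalyst (H2IMes)(PCy3)Cl2Ru=CHPh (10 mol%), toluene (5 mM), 80 °C
Reagents that add atoms: none
Why: Ring-closing metathesis between the vinyl group and the 1,1-disubstituted olefin closes the seven-membered ring (trans-fused to the cyclopentane) and forms the trisubstituted ring olefin, whose geometry is fixed by the ring; the conjugated angelate olefin is inert and no stereocenter is touched.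

Step 9
Reactants: 17 bicyclic diol mono-angelate; 18 4-acetoxybenzoyl chloride
Product: 20 (3R,3aS,4S,8R,8aS)-3-hydroxy-6,8a-dimethyl-8-{[(2Z)-2-methylbut-2-enoyl]oxy}-3-(propan-2-yl)-1,2,3,3a,4,5,8,8a-octahydroazulen-4-yl 4-hydroxybenzoate (the target), via acetoxybenzoate diester 19 (not isolated)
Conditions: 18, Et3N, DMAP (cat.), CH2Cl2, 0 °C to rt; then pyrrolidine, 0 °C
Reagents that add atoms: 4-acetoxybenzoyl chloride, CC(=O)Oc1ccc(cc1)C(=O)Cl
Why: Acylation occurs only at the secondary C6 hydroxyl because the tertiary C4 alcohol is too hindered, and the aryl acetate is then cleaved in the same pot by aminolysis, which is far faster for a phenyl ester than for the alkyl angelate and benzoate esters; no stereocenter is affected.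

**Compound list**

1 | geraniol | CC(C)=CCC/C(C)=C/CO | starting material
2 | N,N-diisopropylcarbamoyl chloride | CC(C)N(C(C)C)C(=O)Cl | starting material
3 | geranyl N,N-diisopropylcarbamate | CC(C)=CCC/C(C)=C/COC(=O)N(C(C)C)C(C)C | intermediate
4 | acrolein | C=CC=O | starting material
5 | (S)-1-lithiogeranyl N,N-diisopropylcarbamate, (−)-sparteine complex (ligand not drawn) | CC(C)=CCC/C(C)=C/[C@H]([Li])OC(=O)N(C(C)C)C(C)C | intermediate (not isolated)
6 | (R)-1-(triisopropoxytitanio)geranyl N,N-diisopropylcarbamate | CC(C)=CCC/C(C)=C/[C@@H]([Ti](OC(C)C)(OC(C)C)OC(C)C)OC(=O)N(C(C)C)C(C)C | intermediate (not isolated)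
7 | (1Z,3S,4R)-4-hydroxy-3-methyl-3-(4-methylpent-3-en-1-yl)hexa-1,5-dien-1-yl N,N-diisopropylcarbamate | O[C@H](C=C)[C@@](C)(CCC=C(C)C)/C=C\OC(=O)N(C(C)C)C(C)C | intermediate
8 | angelic acid | C/C=C(/C)C(=O)O | starting material
9 | angelic 2,4,6-trichlorobenzoic mixed anhydride | C/C=C(/C)C(=O)OC(=O)c1c(Cl)cc(Cl)cc1Cl | intermediate (not isolated)
10 | angelate of 7 | C/C=C(/C)C(=O)O[C@H](C=C)[C@@](C)(CCC=C(C)C)/C=C\OC(=O)N(C(C)C)C(C)C | intermediate
11 | distal epoxide of 10 (both oxirane epimers) | C/C=C(/C)C(=O)O[C@H](C=C)[C@@](C)(CCC1OC1(C)C)/C=C\OC(=O)N(C(C)C)C(C)C | intermediate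
12 | isopropyl ketone, Z-enol carbamate | C/C=C(/C)C(=O)O[C@H](C=C)[C@@](C)(CCC(=O)C(C)C)/C=C\OC(=O)N(C(C)C)C(C)C | intermediate
13 | cyclopentane β-hydroxy aldehyde (Me, CHO and OH all cis) | C/C=C(/C)C(=O)O[C@H](C=C)[C@@]1(C)CC[C@@](O)(C(C)C)[C@@H]1C=O | intermediate
14 | 3-bromo-2-methylprop-1-ene | C=C(C)CBr | starting material
15 | 2-methylallylzinc bromide | C=C(C)C[Zn]Br | intermediate (not isolated)
16 | diene diol mono-angelate | C/C=C(/C)C(=O)O[C@H](C=C)[C@@]1(C)CC[C@@](O)(C(C)C)[C@@H]1[C@@H](O)CC(C)=C | intermediate
17 | bicyclic diol mono-angelate | C/C=C(/C)C(=O)O[C@@H]1C=C(C)C[C@H](O)[C@@H]2[C@]1(C)CC[C@@]2(O)C(C)C | intermediate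
18 | 4-acetoxybenzoyl chloride | CC(=O)Oc1ccc(cc1)C(=O)Cl | starting material
19 | 4-acetoxybenzoate of 17 | C/C=C(/C)C(=O)O[C@@H]1C=C(C)C[C@H](OC(=O)c2ccc(OC(C)=O)cc2)[C@@H]2[C@]1(C)CC[C@@]2(O)C(C)C | intermediate (not isolated)
20 | CNP0273650.2 | C/C=C(/C)C(=O)O[C@@H]1C=C(C)C[C@H](OC(=O)c2ccc(O)cc2)[C@@H]2[C@]1(C)CC[C@@]2(O)C(C)C | target

**Step count and risks**

Total steps: 9. Longest linear sequence: 9 (from geraniol).

The three steps most likely to fail:

Step 2 (enantioselective, quaternary-centre-forming homoaldol reaction). The lithiated geranyl carbamate may not be held in one configuration by sparteine, giving low enantiomeric excess. Fallback, setting out from 3: lithiation with s-BuLi/TMEDA (Et2O, −78 °C), titanation with Ti(OiPr)4 and addition of acrolein give the anti, Z adduct as a racemate, that is 7 together with its (1Z,3R,4S) enantiomer F1. Sharpless kinetic resolution of the mixture (Ti(OiPr)4, D-(−)-diisopropyl tartrate, t-BuOOH, 4 Å sieves, CH2Cl2, −20 °C, about 55% conversion) epoxidises the vinyl group of F1 to the erythro epoxy alcohol F2 and leaves 7 unreacted. The route is rejoined at 7.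

Step 5 (Meinwald rearrangement next to an enol carbamate). Cation–olefin cyclisation, alkyl instead of hydride shift, or premature unselective aldol closure could compete. Fallback, setting out from 3, installs the ketone before the key step: mCPBA gives the 6,7-epoxygeranyl carbamate F3; BF3·OEt2 rearranges it to the keto carbamate F4; ethylene glycol/TsOH (benzene, Dean–Stark) gives the dioxolane carbamate F5; the homoaldol reaction of step 2 on F5 gives the dioxolane homoaldol adduct F6; angeloylation as in step 3 gives the dioxolane angelate F7; PPTS in wet acetone removes the ketal. The route is rejoined at 12.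

Step 6 (enol carbamate as aldol donor toward a ketone). The enol carbamate may be too weak a nucleophile, or the hydroxyl may form on the wrong face. Fallback, setting out from 12: the enol carbamate is hydrolysed (Hg(OAc)2 cat., MeSO3H, aqueous THF) to the keto aldehyde F8, which is closed by an enamine-mediated intramolecular aldol reaction (pyrrolidine/AcOH cat., CH2Cl2) under equilibrating conditions, where the all-cis (Me, CHO, OH) cyclopentane is the thermodynamic product. The route is rejoined at 13.

**Further compounds**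

F1 | step 2 | (1Z,3R,4S)-4-hydroxy-3-methyl-3-(4-methylpent-3-en-1-yl)hexa-1,5-dien-1-yl N,N-diisopropylcarbamate (enantiomer of 7) | O[C@@H](C=C)[C@](C)(CCC=C(C)C)/C=C\OC(=O)N(C(C)C)C(C)C
F2 | step 2 | erythro epoxy alcohol from F1 (vinyl group epoxidised) | O[C@@H]([C@@H]1CO1)[C@](C)(CCC=C(C)C)/C=C\OC(=O)N(C(C)C)C(C)C
F3 | step 5 | (2E)-5-(3,3-dimethyloxiran-2-yl)-3-methylpent-2-en-1-yl N,N-diisopropylcarbamate (racemic) | CC1(C)OC1CC/C(C)=C/COC(=O)N(C(C)C)C(C)C
F4 | step 5 | (2E)-3,7-dimethyl-6-oxooct-2-en-1-yl N,N-diisopropylcarbamate | CC(C)C(=O)CC/C(C)=C/COC(=O)N(C(C)C)C(C)C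
F5 | step 5 | (2E)-3-methyl-5-[2-(propan-2-yl)-1,3-dioxolan-2-yl]pent-2-en-1-yl N,N-diisopropylcarbamate | CC(C)C1(CC/C(C)=C/COC(=O)N(C(C)C)C(C)C)OCCO1
F6 | step 5 | (1Z,3S,4R)-4-hydroxy-3-methyl-3-{2-[2-(propan-2-yl)-1,3-dioxolan-2-yl]ethyl}hexa-1,5-dien-1-yl N,N-diisopropylcarbamate | O[C@H](C=C)[C@@](C)(CCC1(C(C)C)OCCO1)/C=C\OC(=O)N(C(C)C)C(C)C
F7 | step 5 | angelate of F6 | C/C=C(/C)C(=O)O[C@H](C=C)[C@@](C)(CCC1(C(C)C)OCCO1)/C=C\OC(=O)N(C(C)C)C(C)C
F8 | step 6 | (3S,4R)-3-methyl-3-(4-methyl-3-oxopentyl)-1-oxohex-5-en-4-yl (2Z)-2-methylbut-2-enoate | C/C=C(/C)C(=O)O[C@H](C=C)[C@@](C)(CCC(=O)C(C)C)CC=O
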